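**Remarks on the chemistry (assumptions)**

- Supply: the phenol 1, the fluoroaldehydes 2 and 18 and the bromophenol 17 are taken to be catalogue compounds.
- Structures: the ring expansion was mapped atom by atom onto ring C, and precursor skeleton, product 16 and target agree. The former carbonyl carbon becomes the hydroxyl carbon between the ring B ether carbon and a methoxy carbon; the carbinol carbon becomes the methoxy carbon next to the ring CH.
- Alkene geometry: 13 is carried as the (Z)-alkene. An (E)-2-aryloxyvinyl anion has the metal anti-periplanar to the aryloxide and is expected to fragment to acetylene and aryloxide. The (Z)-alkene is the isomer that robust chemistry delivers, and the alkene geometry is erased when ring C aromatises.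
- Step saving: the carbinol oxygen is methylated in the same flask as the squarate addition. The vinyl group is made by adding a stable lithium aryloxyacetylide and semi-hydrogenating, so no tin reagent and no isolated ethynyl ether are needed.

## Structural features

The target is a linear heptameric phlorotannin: seven benzene rings (A to G) joined only by six diaryl ether oxygens, with 17 free phenolic hydroxyls, no ring-to-ring C–C bond and no stereocentre. Ring A is a 2,4,6-trihydroxyphenoxy end, ring G a 3,4,5-trihydroxyphenoxy end, rings B, D and F are 3,5-dihydroxy-1,4-phenylene units and ring E is a 3,5-dihydroxy-1,2-phenylene unit. Ring C is pentaoxygenated: C1 carries the ether to ring B, C3, C4 and C5 carry hydroxyls, C6 carries the ether to ring D, and only C2 is CH. In every bridge the oxygen sits on the left-hand ring between two ortho oxygen substituents, while the carbon it meets on the right-hand ring has at most one ortho substituent, so each bridge is best made from a hindered phenoxide on the left and an electrophilic carbon on the right. The free polyphenol (pyrogallol- and hydroxyquinol-type arrays) oxidises readily, above all in base, so all hydroxyls stay masked as methyl ethers until the last step. The real difficulty is ring C: five contiguous, differentiated oxygens, with the ring D oxygen in the most crowded position, are laborious to set one by one on a benzene ring. The key step exploits the fact that C3, C4, C5 and C6 of ring C with their oxygens map onto the four carbons of squaric acid, while C1 (with the ring B oxygen) and C2 map onto a 2-aryloxyvinyl group, so that ring expansion leaves the C6 oxygen as the only free hydroxyl.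

## Logic of the disconnections

**29 to 28 to 26.** The last operation cuts only the sixteen O–CH3 bonds of 28. The free hydroxyl on ring G of 28 is traced to the formyl group of 26, because that formyl group is what activated ring G for its attachment. The forward demands are a dealkylating agent that spares diaryl ethers and an oxygen insertion that touches only the aldehyde.

**26 to 16 + 25.** The bond cut is between the C6 oxygen of ring C and C1 of ring D. This is the central bridge and divides seven rings into three and four. The polarity is the natural one: 16 supplies the crowded oxygen and 25 a bromide flanked only by hydrogens. The forward step must be a C–O coupling that accepts a di-ortho-substituted phenoxide.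

**25 back to 17, 18 and 2.** The aryl C–O bonds F–G, E–F and D–E are cut in turn (25 to 24 + 2, 24 from 22, 22 to 21 + 2, 21 from 19, 19 to 17 + 18). Each right-hand ring arrives as a fluorobenzaldehyde whose formyl group first activates the fluoride and then, after oxygen insertion, becomes the next hindered phenol. This reduces a tetramer to three catalogue compounds. The forward demands are that the bromide of 17 survives and that the deactivated fluoroarenes still react.

**16 to 13 (key).** The ring C bond between C6 (hydroxyl carbon) and C1 (ring B ether carbon) is cut and C6 is reconnected to C3, regenerating a four-membered ring. A pentaoxygenated arene is thereby reduced to a squarate-derived cyclobutenone carrying a 2-aryloxyvinyl group. The forward step needs thermal ring opening with the vinyl group turned inward.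

**13 to 12 to 7 + 8.** The (Z)-alkene of 13 comes from the alkyne of 12 by syn addition of hydrogen. In 12 the bond between the carbinol carbon and the alkyne, and the carbinol O–CH3 bond, are cut to give 8 and the acetylide derived from 7. The forward step needs clean 1,2-addition to one squarate carbonyl and immediate capping of the alkoxide.

**7 to 5 + 6, and 5 to 3 to 1 + 2.** The vinylic C–O bond of 7 is cut to the phenol 5 and the two-carbon unit 6. The A–B ether of 5 is cut by the same fluoroaldehyde logic as above, which makes 2 a building block used four times in the route.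

## Other disconnections considered

Alternative 1: The cut is at both C–O bonds of ring E. In the forward sense, the cationic cyclopentadienylruthenium dichlorodimethoxybenzene complex A1 would take the ring D phenoxide of the A-to-D tetramer phenol A2 at the chlorine flanked by hydrogen. It would then take the phenoxide of the F–G dimer phenol A3 at the chlorine next to methoxy, giving the metal-bound permethylated heptamer A4. Release of the arene would give the permethylated heptamer A5, and demethylation would give 29.
- In favour: π-complexation turns the electron-rich dichloroarene of A1 into a strong addition–elimination electrophile under mild, non-oxidative conditions. The most congested bridge (D–E) is formed without copper, and three fragments are joined in one vessel. On convergence of the right-hand half this is better than the chosen plan, which spends steps 7 to 10 on the same two bridges.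
- Against: site selectivity rests only on steric discrimination between the two chlorines of A1. The second substitution, by A3, must occur next to a methoxy group and a bulky new aryloxy group on a ring that has just become more electron-rich. The metal is stoichiometric and must be removed from a molecule with six other electron-rich rings it could migrate to. Two end steps (decomplexation of A4, demethylation of A5) remain.
- Comparison: structurally it addresses ring E, which the chosen route handles with the same activation idea using 18, where the activator becomes the ring oxygen. Mechanistically the two are equals (addition–elimination). It does not solve ring C, so A2 would still have to come from 16.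

Alternative 2: The cut is at two C–C bonds of ring F, which is assembled from a four-carbon unit, the racemic 3-ethoxy-4-aryloxycyclobutenone A6, and a two-carbon unit, the ethynyl ether A7 of the benzyl-protected ring E phenol. Heating would open A6 to a ketene that adds [2+2] to A7; a second ring opening, 6-electron closure and tautomerisation (Danheiser benzannulation) would give the E–F–G trimer phenol A8.
- In favour: it belongs to the same mechanistic family as step 6 and forms two C–C bonds in one operation, so on bonds per step it is the better. Both ether oxygens of ring F arrive already attached, and the regiochemistry is fixed by the polarisation of the ynol ether.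
- Against: ring F is a symmetrical unit that steps 9 and 10 build from a catalogue compound without any regiochemical question. A6 and the polymerisation-prone A7 each need several steps. After debenzylation of A8 the ring E oxygen would have to be joined to a ring D carbon flanked by two methoxy groups, which is the wrong polarity for that bridge. Ethyl, methyl and benzyl ethers must all be handled.
- Comparison: equal in mechanistic pedigree, superior in bonds formed, inferior in step economy and in where the effort is spent. Ring C stays unsolved.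

Alternative 3: The cut is at the two ring A C–C bonds that join the hydroxyl carbons flanking the ether carbon to their outer neighbours. Diethyl 3-oxopentanedioate A9 would be acylated twice by the diethyl aryloxymalonate A10 of the B-to-G hexamer under NaOEt, closing ring A as the diester A11. Ester hydrolysis, double decarboxylation and demethylation would follow.
- In favour: two C–C bonds and a ring from the very cheap A9 (the equal of Alternative 2 in bonds per step), and ring A hydroxyls delivered free and regiodefined.
- Against: ring A is the easiest ring of the target and is available as 1. The condensation would be the last skeletal step of a fully linear sequence, run hot and strongly basic on the most valuable intermediate. The hindered aryloxymalonate invites retro-Claisen cleavage and loss of aryloxide. A10 itself lies at least one step beyond the hexameric ether array.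
- Comparison: structurally it solves an unproblematic ring. Mechanistically it is a classical ionic condensation, robust in principle but unproven at this size. In step economy it is the weakest of the four plans.

Key step: step 6

## Route

Step 1
Reactants: 1 2,4,6-trimethoxyphenol; 2 4-fluoro-2,6-dimethoxybenzaldehyde
Product: 3 2,6-dimethoxy-4-(2,4,6-trimethoxyphenoxy)benzaldehyde
Conditions: Cs2CO3, DMSO, 110 °C, argon
Reagents that add atoms: none
Why: Nucleophilic aromatic substitution (addition–elimination): the phenoxide of 1 attacks the fluorine-bearing carbon of 2 and the para formyl group stabilises the anionic adduct; the methoxy groups of 2 are meta to the reacting carbon and slow the reaction without blocking it.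

Step 2
Reactants: 3 2,6-dimethoxy-4-(2,4,6-trimethoxyphenoxy)benzaldehyde
Product: 5 2,6-dimethoxy-4-(2,4,6-trimethoxyphenoxy)phenol, via aryl formate 4 (not isolated)
Conditions: mCPBA, CH2Cl2, 0 °C to rt; then K2CO3 (cat.), MeOH, rt, argon
Reagents that add atoms: mCPBA (3-chloroperoxybenzoic acid), OOC(=O)c1cccc(Cl)c1
Why: Baeyer–Villiger (Dakin-type) oxidation: the electron-rich aryl group migrates in preference to hydrogen to give formate 4, and mild methanolysis frees the hindered phenol only after the oxidant is gone.

Step 3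
Reactants: 5 2,6-dimethoxy-4-(2,4,6-trimethoxyphenoxy)phenol; 6 trichloroethylene
Product: 7 2-[(E)-1,2-dichloroethenyloxy]-1,3-dimethoxy-5-(2,4,6-trimethoxyphenoxy)benzene
Conditions: K2CO3, DMF, 70 °C
Reagents that add atoms: none
Why: Base removes HCl from 6 to give dichloroacetylene at low stationary concentration, and the phenoxide adds to it in anti fashion (phenoxide addition to a haloalkyne), which places the two chlorines trans.

Step 4
Reactants: 7 2-[(E)-1,2-dichloroethenyloxy]-1,3-dimethoxy-5-(2,4,6-trimethoxyphenoxy)benzene; 8 dimethyl squarate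
Product: 12 racemic 2,3,4-trimethoxy-4-{[2,6-dimethoxy-4-(2,4,6-trimethoxyphenoxy)phenoxy]ethynyl}cyclobut-2-en-1-one, via chloroethynyl ether 9 (not isolated), via lithium aryloxyacetylide 10 (not isolated), via lithium cyclobutenolate 11 (not isolated)
Conditions: n-BuLi (2.05 equiv), THF, −78 to −40 °C; then 8, −78 °C; then MeOTf, −78 to 0 °C
Reagents that add atoms: methyl trifluoromethanesulfonate, COS(=O)(=O)C(F)(F)F
Why: The first equivalent of n-BuLi eliminates HCl to give 9 and the second exchanges chlorine for lithium (the dichlorovinyl ether route to lithium alkoxyacetylides); 10 adds 1,2 to one squarate carbonyl (organolithium–squarate addition), and the tertiary alkoxide 11 is capped at once by the hard methylating agent, the new quaternary stereocentre forming as a racemate.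

Step 5
Reactants: 12 racemic 2,3,4-trimethoxy-4-{[2,6-dimethoxy-4-(2,4,6-trimethoxyphenoxy)phenoxy]ethynyl}cyclobut-2-en-1-one
Product: 13 racemic 2,3,4-trimethoxy-4-{(Z)-2-[2,6-dimethoxy-4-(2,4,6-trimethoxyphenoxy)phenoxy]ethenyl}cyclobut-2-en-1-one
Conditions: H2 (1 atm), Pd/CaCO3 poisoned with Pb(OAc)2, quinoline, EtOAc, rt
Reagents that add atoms: none
Why: Lindlar semi-hydrogenation: syn delivery of hydrogen on the poisoned palladium surface gives the (Z)-enol ether, the tetrasubstituted ring alkene and the aryl ethers being inert; working at room temperature protects the heat-sensitive cyclobutenone.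

Step 6
Reactants: 13 racemic 2,3,4-trimethoxy-4-{(Z)-2-[2,6-dimethoxy-4-(2,4,6-trimethoxyphenoxy)phenoxy]ethenyl}cyclobut-2-en-1-one
Product: 16 6-[2,6-dimethoxy-4-(2,4,6-trimethoxyphenoxy)phenoxy]-2,3,4-trimethoxyphenol, via dienylketene 14 (not isolated), via cyclohexadienone 15 (not isolated)
Conditions: toluene (degassed, 0.01 M), 110 °C, argon
Reagents that add atoms: none
Why: This is a Moore rearrangement, the thermal ring expansion of 4-alkenyl-4-alkoxycyclobutenones to hydroquinone monoethers. Heating cleaves the C1–C4 bond of the cyclobutenone in a conrotatory 4-electron electrocyclic opening to give dienylketene 14. The ketene carbon then bonds to the aryloxy-bearing vinyl terminus in a thermal, disrotatory 6-electron electrocyclisation, the only ring-forming event, which gives cyclohexadienone 15; this tautomerises irreversibly to the arene 16. The selectivity required is torquoselectivity in the opening: the methoxy donor on C4 rotates outward, so the vinyl group turns inward and lies cis to the ketene, and any ketene formed in the other sense can only reclose to 13 and try again. Regiochemistry is not a variable, because the three squarate-derived carbons bring three contiguous methoxy groups, the former carbonyl carbon becomes the single free hydroxyl and the vinyl ether carbon arrives next to it carrying rings A and B. The (Z)-geometry puts the aryloxy group on the inside of the closing triene, but the sp-hybridised ketene terminus is sterically slim and carries no inward substituent of its own, so closure should remain fast relative to the rate-limiting ring opening. The stereocentre of 13 and the transient one of 15 are both destroyed, so no stereocentre is formed and the racemic precursor is of no consequence. High dilution and exclusion of air are specified to suppress ketene dimerisation and oxidation of the electron-rich phenol.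

Step 7
Reactants: 17 4-bromo-2,6-dimethoxyphenol; 18 2-fluoro-4,6-dimethoxybenzaldehyde
Product: 19 2-(4-bromo-2,6-dimethoxyphenoxy)-4,6-dimethoxybenzaldehyde
Conditions: Cs2CO3, DMSO, 100 °C, argon
Reagents that add atoms: none
Why: Nucleophilic aromatic substitution: the ortho formyl group activates the fluoride of 18 towards the hindered phenoxide of 17, while the unactivated bromide is untouched.

Step 8
Reactants: 19 2-(4-bromo-2,6-dimethoxyphenoxy)-4,6-dimethoxybenzaldehyde
Product: 21 2-(4-bromo-2,6-dimethoxyphenoxy)-4,6-dimethoxyphenol, via aryl formate 20 (not isolated)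
Conditions: mCPBA, CH2Cl2, 0 °C to rt; then K2CO3 (cat.), MeOH, rt, argon
Reagents that add atoms: mCPBA (3-chloroperoxybenzoic acid), OOC(=O)c1cccc(Cl)c1
Why: Baeyer–Villiger oxidation with aryl migration converts the formyl group into the ring E oxygen that will bond to ring F; the aryl bromide is inert to the peracid.

Step 9
Reactants: 21 2-(4-bromo-2,6-dimethoxyphenoxy)-4,6-dimethoxyphenol; 2 4-fluoro-2,6-dimethoxybenzaldehyde
Product: 22 4-[2-(4-bromo-2,6-dimethoxyphenoxy)-4,6-dimethoxyphenoxy]-2,6-dimethoxybenzaldehyde
Conditions: Cs2CO3, DMSO, 110 °C, argon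
Reagents that add atoms: none
Why: Nucleophilic aromatic substitution as in step 1; the reacting carbon of 2 has no ortho substituent, so even the phenoxide of 21, which sits between an aryloxy and a methoxy group, can approach.

Step 10
Reactants: 22 4-[2-(4-bromo-2,6-dimethoxyphenoxy)-4,6-dimethoxyphenoxy]-2,6-dimethoxybenzaldehyde
Product: 24 4-[2-(4-bromo-2,6-dimethoxyphenoxy)-4,6-dimethoxyphenoxy]-2,6-dimethoxyphenol, via aryl formate 23 (not isolated)
Conditions: mCPBA, CH2Cl2, 0 °C to rt; then K2CO3 (cat.), MeOH, rt, argon
Reagents that add atoms: mCPBA (3-chloroperoxybenzoic acid), OOC(=O)c1cccc(Cl)c1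
Why: Baeyer–Villiger oxidation of the di-ortho-methoxy aldehyde with aryl migration, then methanolysis of the formate, as in step 2.

Step 11
Reactants: 24 4-[2-(4-bromo-2,6-dimethoxyphenoxy)-4,6-dimethoxyphenoxy]-2,6-dimethoxyphenol; 2 4-fluoro-2,6-dimethoxybenzaldehyde
Product: 25 4-{4-[2-(4-bromo-2,6-dimethoxyphenoxy)-4,6-dimethoxyphenoxy]-2,6-dimethoxyphenoxy}-2,6-dimethoxybenzaldehyde
Conditions: Cs2CO3, DMSO, 110 °C, argon
Reagents that add atoms: none
Why: Third use of the same nucleophilic aromatic substitution; it installs ring G with its middle oxygen latent as a formyl group, so no free phenol is present during the copper coupling.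

Step 12
Reactants: 16 6-[2,6-dimethoxy-4-(2,4,6-trimethoxyphenoxy)phenoxy]-2,3,4-trimethoxyphenol; 25 4-{4-[2-(4-bromo-2,6-dimethoxyphenoxy)-4,6-dimethoxyphenoxy]-2,6-dimethoxyphenoxy}-2,6-dimethoxybenzaldehyde
Product: 26 heptamer aldehyde (ring G as 4-formyl-3,5-dimethoxyphenoxy; every other hydroxyl of the target as its methyl ether)
Conditions: CuI (20 mol %), picolinic acid (40 mol %), K3PO4, DMSO, 90 °C, argon
Reagents that add atoms: none
Why: Ullmann diaryl ether synthesis with a copper–picolinate catalyst, a system suited to di-ortho-substituted phenols; the bromide on ring D is flanked only by hydrogens, and the aryloxide para to the formyl group of ring G is a far poorer leaving group than fluoride, so no ether exchange is expected at this temperature.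

Step 13
Reactants: 26 heptamer aldehyde (ring G as 4-formyl-3,5-dimethoxyphenoxy; every other hydroxyl of the target as its methyl ether)
Product: 28 hexadeca-O-methyl ether of the target with the 4-hydroxyl of ring G free, via heptamer formate 27 (not isolated)
Conditions: mCPBA (1.2 equiv), CH2Cl2, 0 °C; then K2CO3 (cat.), MeOH, rt, argon
Reagents that add atoms: mCPBA (3-chloroperoxybenzoic acid), OOC(=O)c1cccc(Cl)c1
Why: Baeyer–Villiger oxidation of the only carbonyl group; aryl migration from a di-ortho-methoxy aldehyde is fast at 0 °C, which allows near-stoichiometric peracid and spares the electron-rich rings.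

Step 14
Reactants: 28 hexadeca-O-methyl ether of the target with the 4-hydroxyl of ring G free
Product: 29 CNP0351377.0 (the heptadecahydroxy heptamer)
Conditions: BBr3 (excess), CH2Cl2, −78 °C to rt; then MeOH, H2O, argon
Reagents that add atoms: none
Why: Lewis-acid ether cleavage: bromide attacks the methyl carbon of each boron-complexed aryl methyl ether, whereas the diaryl ether bridges offer no sp3 carbon and persist; hydrolysis of the aryl borates frees all phenols.

## Compound list

1 | 2,4,6-trimethoxyphenol | COc1cc(OC)c(O)c(OC)c1 | starting material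
2 | 4-fluoro-2,6-dimethoxybenzaldehyde | COc1cc(F)cc(OC)c1C=O | starting material
3 | 2,6-dimethoxy-4-(2,4,6-trimethoxyphenoxy)benzaldehyde | COc1cc(OC)c(Oc2cc(OC)c(C=O)c(OC)c2)c(OC)c1 | intermediate
4 | 2,6-dimethoxy-4-(2,4,6-trimethoxyphenoxy)phenyl formate | COc1cc(OC)c(Oc2cc(OC)c(OC=O)c(OC)c2)c(OC)c1 | intermediate
5 | 2,6-dimethoxy-4-(2,4,6-trimethoxyphenoxy)phenol (A-B phenol) | COc1cc(OC)c(Oc2cc(OC)c(O)c(OC)c2)c(OC)c1 | intermediate
6 | trichloroethylene | ClC=C(Cl)Cl | starting material
7 | 2-[(E)-1,2-dichloroethenyloxy]-1,3-dimethoxy-5-(2,4,6-trimethoxyphenoxy)benzene | Cl/C=C(/Cl)Oc1c(OC)cc(Oc2c(OC)cc(OC)cc2OC)cc1OC | intermediate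
8 | dimethyl squarate (3,4-dimethoxycyclobut-3-ene-1,2-dione) | COC1=C(OC)C(=O)C1=O | starting material
9 | 2-(chloroethynyloxy)-1,3-dimethoxy-5-(2,4,6-trimethoxyphenoxy)benzene | ClC#COc1c(OC)cc(Oc2c(OC)cc(OC)cc2OC)cc1OC | intermediate
10 | lithium [2,6-dimethoxy-4-(2,4,6-trimethoxyphenoxy)phenoxy]acetylide | [Li]C#COc1c(OC)cc(Oc2c(OC)cc(OC)cc2OC)cc1OC | intermediate
11 | lithium 1-{[2,6-dimethoxy-4-(2,4,6-trimethoxyphenoxy)phenoxy]ethynyl}-2,3-dimethoxy-4-oxocyclobut-2-en-1-olate (racemic) | [Li+].COC1=C(OC)C([O-])(C#COc2c(OC)cc(Oc3c(OC)cc(OC)cc3OC)cc2OC)C1=O | intermediate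
12 | racemic 2,3,4-trimethoxy-4-{[2,6-dimethoxy-4-(2,4,6-trimethoxyphenoxy)phenoxy]ethynyl}cyclobut-2-en-1-one | COC1=C(OC)C(OC)(C#COc2c(OC)cc(Oc3c(OC)cc(OC)cc3OC)cc2OC)C1=O | intermediate
13 | racemic 2,3,4-trimethoxy-4-{(Z)-2-[2,6-dimethoxy-4-(2,4,6-trimethoxyphenoxy)phenoxy]ethenyl}cyclobut-2-en-1-one | COC1=C(OC)C(OC)(/C=C\Oc2c(OC)cc(Oc3c(OC)cc(OC)cc3OC)cc2OC)C1=O | intermediate
14 | (3Z,5Z)-6-[2,6-dimethoxy-4-(2,4,6-trimethoxyphenoxy)phenoxy]-2,3,4-trimethoxyhexa-1,3,5-trien-1-one (dienylketene) | O=C=C(OC)/C(OC)=C(OC)\C=C/Oc1c(OC)cc(Oc2c(OC)cc(OC)cc2OC)cc1OC | intermediate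
15 | racemic 6-[2,6-dimethoxy-4-(2,4,6-trimethoxyphenoxy)phenoxy]-2,3,4-trimethoxycyclohexa-2,4-dien-1-one | O=C1C(OC)=C(OC)C(OC)=CC1Oc1c(OC)cc(Oc2c(OC)cc(OC)cc2OC)cc1OC | intermediate
16 | 6-[2,6-dimethoxy-4-(2,4,6-trimethoxyphenoxy)phenoxy]-2,3,4-trimethoxyphenol (A-B-C phenol) | COc1cc(Oc2c(OC)cc(Oc3c(OC)cc(OC)cc3OC)cc2OC)c(O)c(OC)c1OC | intermediate
17 | 4-bromo-2,6-dimethoxyphenol | COc1cc(Br)cc(OC)c1O | starting material
18 | 2-fluoro-4,6-dimethoxybenzaldehyde | COc1cc(F)c(C=O)c(OC)c1 | starting material
19 | 2-(4-bromo-2,6-dimethoxyphenoxy)-4,6-dimethoxybenzaldehyde | COc1cc(OC)c(C=O)c(Oc2c(OC)cc(Br)cc2OC)c1 | intermediate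
20 | 2-(4-bromo-2,6-dimethoxyphenoxy)-4,6-dimethoxyphenyl formate | COc1cc(OC)c(OC=O)c(Oc2c(OC)cc(Br)cc2OC)c1 | intermediate
21 | 2-(4-bromo-2,6-dimethoxyphenoxy)-4,6-dimethoxyphenol | COc1cc(OC)c(O)c(Oc2c(OC)cc(Br)cc2OC)c1 | intermediate
22 | 4-[2-(4-bromo-2,6-dimethoxyphenoxy)-4,6-dimethoxyphenoxy]-2,6-dimethoxybenzaldehyde | COc1cc(OC)c(Oc2cc(OC)c(C=O)c(OC)c2)c(Oc2c(OC)cc(Br)cc2OC)c1 | intermediate
23 | 4-[2-(4-bromo-2,6-dimethoxyphenoxy)-4,6-dimethoxyphenoxy]-2,6-dimethoxyphenyl formate | COc1cc(OC)c(Oc2cc(OC)c(OC=O)c(OC)c2)c(Oc2c(OC)cc(Br)cc2OC)c1 | intermediate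
24 | 4-[2-(4-bromo-2,6-dimethoxyphenoxy)-4,6-dimethoxyphenoxy]-2,6-dimethoxyphenol | COc1cc(OC)c(Oc2cc(OC)c(O)c(OC)c2)c(Oc2c(OC)cc(Br)cc2OC)c1 | intermediate
25 | 4-{4-[2-(4-bromo-2,6-dimethoxyphenoxy)-4,6-dimethoxyphenoxy]-2,6-dimethoxyphenoxy}-2,6-dimethoxybenzaldehyde (D-E-F-G bromide) | COc1cc(OC)c(Oc2cc(OC)c(Oc3cc(OC)c(C=O)c(OC)c3)c(OC)c2)c(Oc2c(OC)cc(Br)cc2OC)c1 | intermediate
26 | heptamer aldehyde (ring G as 4-formyl-3,5-dimethoxyphenoxy; all other hydroxyls methylated) | COc1cc(OC)c(Oc2cc(OC)c(Oc3cc(OC)c(OC)c(OC)c3Oc3cc(OC)c(Oc4cc(OC)cc(OC)c4Oc4cc(OC)c(Oc5cc(OC)c(C=O)c(OC)c5)c(OC)c4)c(OC)c3)c(OC)c2)c(OC)c1 | intermediate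
27 | heptamer formate (ring G as 4-formyloxy-3,5-dimethoxyphenoxy) | COc1cc(OC)c(Oc2cc(OC)c(Oc3cc(OC)c(OC)c(OC)c3Oc3cc(OC)c(Oc4cc(OC)cc(OC)c4Oc4cc(OC)c(Oc5cc(OC)c(OC=O)c(OC)c5)c(OC)c4)c(OC)c3)c(OC)c2)c(OC)c1 | intermediate
28 | hexadeca-O-methyl ether of the target with the 4-hydroxyl of ring G free | COc1cc(OC)c(Oc2cc(OC)c(Oc3cc(OC)c(OC)c(OC)c3Oc3cc(OC)c(Oc4cc(OC)cc(OC)c4Oc4cc(OC)c(Oc5cc(OC)c(O)c(OC)c5)c(OC)c4)c(OC)c3)c(OC)c2)c(OC)c1 | intermediate
29 | CNP0351377.0 | Oc1cc(O)c(Oc2cc(O)c(Oc3cc(O)c(O)c(O)c3Oc3cc(O)c(Oc4cc(O)cc(O)c4Oc4cc(O)c(Oc5cc(O)c(O)c(O)c5)c(O)c4)c(O)c3)c(O)c2)c(O)c1 | target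

## Step count and least certain steps

Total: 14 steps. Longest linear sequence: 9 steps (1 to 6, then 12 to 14); the D-to-G branch (steps 7 to 11) is 5 steps before the convergence.

**Step 6 (key step).** The aryloxy group has to swing through the inside of the closing triene. If this retards the 6-electron closure, the ketene has time to dimerise or be trapped by adventitious nucleophiles. The product phenol may also oxidise in air at 110 °C. Fallback, setting out from 5 and returning at 16; it gives up the squarate and takes ring C from a pre-oxygenated benzene, whose formyl group first assists the ether coupling and then becomes the hydroxyl: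
- The catalogue compound 5-bromo-1,2,3-trimethoxybenzene F1 would be formylated at one of its two equivalent free positions (Cl2CHOMe, TiCl4, CH2Cl2, 0 °C; Rieche formylation) to 6-bromo-2,3,4-trimethoxybenzaldehyde F2.
- Ullmann coupling of 5 with F2 (CuI, picolinic acid, K3PO4, DMSO, 90 °C), assisted by the ortho formyl group, would give the A-B-C aldehyde F3.
- mCPBA and then K2CO3 in MeOH would give, through the A-B-C formate F4, the phenol 16.
This path is held in reserve because it depends on a copper coupling between a di-ortho-substituted phenoxide and an ortho-substituted, electron-rich bromide.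

**Step 12.** C–O bond formation at copper may be slow with a phenoxide flanked by an aryloxy and a methoxy group, so that hydrodebromination of the bromide or arylation of the ligand competes. Fallback, setting out from 16 and returning at 26: rings D to G are added one at a time by the substitution and oxygen-insertion cycle of steps 1 and 2, with no metal involved.
- 16 and 2 (Cs2CO3, DMSO) would give the A-to-D aldehyde F5. mCPBA then methanolysis would give, through the A-to-D formate F6, the A-to-D phenol F7.
- F7 and 18 would give the A-to-E aldehyde F8, oxidised through the A-to-E formate F9 to the A-to-E phenol F10.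
- F10 and 2 would give the A-to-F aldehyde F11, oxidised through the A-to-F formate F12 to the A-to-F phenol F13.
- A final substitution of F13 on 2 gives 26.
This costs six extra steps and all convergence, but uses only reaction types already in the route.

**Step 5.** Hydrogen uptake may stall because the alkyne lies between a quaternary carbon and a 2,6-disubstituted aryloxy group, or reduction may run on to the saturated ether. Fallback, setting out from 7 and returning at 13:
- n-BuLi then MeOH quench at −78 °C would give the aryl ethynyl ether F14.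
- Radical hydrostannylation (Bu3SnH, Et3B, trace air, toluene, low temperature) should give by kinetic anti addition the (Z)-2-(aryloxy)vinylstannane F15.
- Tin–lithium exchange with n-BuLi at −78 °C gives the (Z)-2-(aryloxy)vinyllithium F16, in which lithium is syn to the aryloxy oxygen and not disposed to anti elimination.
- Addition to 8 gives the lithium cyclobutenolate F17, and MeOTf gives 13.

**Step 14.** Cleavage of sixteen ethers may stop short and leave partly methylated congeners, and the free polyphenol may degrade oxidatively during isolation. Fallback, setting out from 28 and returning at 29: the crude BBr3 product is acetylated (Ac2O, pyridine) to the heptadecaacetate F18, which is stable and can be purified on silica. Acid-catalysed methanolysis (HCl in MeOH, argon) then releases 29.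

## Further compounds

F1 | step 6 | 5-bromo-1,2,3-trimethoxybenzene | COc1cc(Br)cc(OC)c1OC
F2 | step 6 | 6-bromo-2,3,4-trimethoxybenzaldehyde | COc1cc(Br)c(C=O)c(OC)c1OC
F3 | step 6 | 6-[2,6-dimethoxy-4-(2,4,6-trimethoxyphenoxy)phenoxy]-2,3,4-trimethoxybenzaldehyde (A-B-C aldehyde) | COc1cc(Oc2c(OC)cc(Oc3c(OC)cc(OC)cc3OC)cc2OC)c(C=O)c(OC)c1OC
F4 | step 6 | 6-[2,6-dimethoxy-4-(2,4,6-trimethoxyphenoxy)phenoxy]-2,3,4-trimethoxyphenyl formate (A-B-C formate) | COc1cc(Oc2c(OC)cc(Oc3c(OC)cc(OC)cc3OC)cc2OC)c(OC=O)c(OC)c1OC
F5 | step 12 | A-to-D aldehyde (ring D as 4-formyl-3,5-dimethoxyphenoxy) | COc1cc(OC)c(Oc2cc(OC)c(Oc3cc(OC)c(OC)c(OC)c3Oc3cc(OC)c(C=O)c(OC)c3)c(OC)c2)c(OC)c1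
F6 | step 12 | A-to-D formate | COc1cc(OC)c(Oc2cc(OC)c(Oc3cc(OC)c(OC)c(OC)c3Oc3cc(OC)c(OC=O)c(OC)c3)c(OC)c2)c(OC)c1
F7 | step 12 | A-to-D phenol | COc1cc(OC)c(Oc2cc(OC)c(Oc3cc(OC)c(OC)c(OC)c3Oc3cc(OC)c(O)c(OC)c3)c(OC)c2)c(OC)c1
F8 | step 12 | A-to-E aldehyde (ring E as 2-formyl-3,5-dimethoxyphenoxy) | COc1cc(OC)c(Oc2cc(OC)c(Oc3cc(OC)c(OC)c(OC)c3Oc3cc(OC)c(Oc4cc(OC)cc(OC)c4C=O)c(OC)c3)c(OC)c2)c(OC)c1
F9 | step 12 | A-to-E formate | COc1cc(OC)c(Oc2cc(OC)c(Oc3cc(OC)c(OC)c(OC)c3Oc3cc(OC)c(Oc4cc(OC)cc(OC)c4OC=O)c(OC)c3)c(OC)c2)c(OC)c1
F10 | step 12 | A-to-E phenol | COc1cc(OC)c(Oc2cc(OC)c(Oc3cc(OC)c(OC)c(OC)c3Oc3cc(OC)c(Oc4cc(OC)cc(OC)c4O)c(OC)c3)c(OC)c2)c(OC)c1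
F11 | step 12 | A-to-F aldehyde (ring F as 4-formyl-3,5-dimethoxyphenoxy) | COc1cc(OC)c(Oc2cc(OC)c(Oc3cc(OC)c(OC)c(OC)c3Oc3cc(OC)c(Oc4cc(OC)cc(OC)c4Oc4cc(OC)c(C=O)c(OC)c4)c(OC)c3)c(OC)c2)c(OC)c1
F12 | step 12 | A-to-F formate | COc1cc(OC)c(Oc2cc(OC)c(Oc3cc(OC)c(OC)c(OC)c3Oc3cc(OC)c(Oc4cc(OC)cc(OC)c4Oc4cc(OC)c(OC=O)c(OC)c4)c(OC)c3)c(OC)c2)c(OC)c1
F13 | step 12 | A-to-F phenol | COc1cc(OC)c(Oc2cc(OC)c(Oc3cc(OC)c(OC)c(OC)c3Oc3cc(OC)c(Oc4cc(OC)cc(OC)c4Oc4cc(OC)c(O)c(OC)c4)c(OC)c3)c(OC)c2)c(OC)c1
F14 | step 5 | 2-(ethynyloxy)-1,3-dimethoxy-5-(2,4,6-trimethoxyphenoxy)benzene | C#COc1c(OC)cc(Oc2c(OC)cc(OC)cc2OC)cc1OC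
F15 | step 5 | tributyl{(Z)-2-[2,6-dimethoxy-4-(2,4,6-trimethoxyphenoxy)phenoxy]ethenyl}stannane | CCCC[Sn](CCCC)(CCCC)/C=C\Oc1c(OC)cc(Oc2c(OC)cc(OC)cc2OC)cc1OC
F16 | step 5 | (Z)-2-[2,6-dimethoxy-4-(2,4,6-trimethoxyphenoxy)phenoxy]ethenyllithium | [Li]/C=C\Oc1c(OC)cc(Oc2c(OC)cc(OC)cc2OC)cc1OC
F17 | step 5 | lithium 1-{(Z)-2-[2,6-dimethoxy-4-(2,4,6-trimethoxyphenoxy)phenoxy]ethenyl}-2,3-dimethoxy-4-oxocyclobut-2-en-1-olate (racemic) | [Li+].COC1=C(OC)C([O-])(/C=C\Oc2c(OC)cc(Oc3c(OC)cc(OC)cc3OC)cc2OC)C1=O
F18 | step 14 | heptadecaacetate of the target | CC(=O)Oc1cc(OC(C)=O)c(Oc2cc(OC(C)=O)c(Oc3cc(OC(C)=O)c(OC(C)=O)c(OC(C)=O)c3Oc3cc(OC(C)=O)c(Oc4cc(OC(C)=O)cc(OC(C)=O)c4Oc4cc(OC(C)=O)c(Oc5cc(OC(C)=O)c(OC(C)=O)c(OC(C)=O)c5)c(OC(C)=O)c4)c(OC(C)=O)c3)c(OC(C)=O)c2)c(OC(C)=O)c1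
A1 | alternative 1 | [(C5H5)Ru(1,2-dichloro-3,5-dimethoxybenzene)]PF6 | COc1cc(OC)c(Cl)c(Cl)c1.[Ru+2].c1cc[cH-]c1.F[P-](F)(F)(F)(F)F
A2 | alternative 1 | permethylated A-to-D tetramer with free ring D phenol | COc1cc(OC)c(Oc2cc(OC)c(Oc3cc(OC)c(OC)c(OC)c3Oc3cc(OC)c(O)c(OC)c3)c(OC)c2)c(OC)c1
A3 | alternative 1 | 3,5-dimethoxy-4-(3,4,5-trimethoxyphenoxy)phenol (F-G dimer phenol) | COc1cc(O)cc(OC)c1Oc1cc(OC)c(OC)c(OC)c1
A4 | alternative 1 | [(C5H5)Ru(permethylated heptamer, bound at ring E)]PF6 | COc1cc(OC)c(Oc2cc(OC)c(Oc3cc(OC)c(OC)c(OC)c3Oc3cc(OC)c(Oc4cc(OC)cc(OC)c4Oc4cc(OC)c(Oc5cc(OC)c(OC)c(OC)c5)c(OC)c4)c(OC)c3)c(OC)c2)c(OC)c1.[Ru+2].c1cc[cH-]c1.F[P-](F)(F)(F)(F)F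
A5 | alternative 1 | permethylated heptamer (heptadeca-O-methyl ether of the target) | COc1cc(OC)c(Oc2cc(OC)c(Oc3cc(OC)c(OC)c(OC)c3Oc3cc(OC)c(Oc4cc(OC)cc(OC)c4Oc4cc(OC)c(Oc5cc(OC)c(OC)c(OC)c5)c(OC)c4)c(OC)c3)c(OC)c2)c(OC)c1
A6 | alternative 2 | racemic 3-ethoxy-4-(3,4,5-trimethoxyphenoxy)cyclobut-2-en-1-one | CCOC1=CC(=O)C1Oc1cc(OC)c(OC)c(OC)c1
A7 | alternative 2 | 1-(benzyloxy)-2-(ethynyloxy)-3,5-dimethoxybenzene | C#COc1c(OCc2ccccc2)cc(OC)cc1OC
A8 | alternative 2 | protected E-F-G trimer with one free ring F phenol | CCOc1cc(Oc2c(OCc3ccccc3)cc(OC)cc2OC)cc(O)c1Oc1cc(OC)c(OC)c(OC)c1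
A9 | alternative 3 | diethyl 3-oxopentanedioate | CCOC(=O)CC(=O)CC(=O)OCC
A10 | alternative 3 | diethyl aryloxymalonate of the permethylated B-to-G hexamer | CCOC(=O)C(Oc1cc(OC)c(Oc2cc(OC)c(OC)c(OC)c2Oc2cc(OC)c(Oc3cc(OC)cc(OC)c3Oc3cc(OC)c(Oc4cc(OC)c(OC)c(OC)c4)c(OC)c3)c(OC)c2)c(OC)c1)C(=O)OCC
A11 | alternative 3 | diethyl 2,4,6-trihydroxy-5-(hexamer aryloxy)benzene-1,3-dicarboxylate | CCOC(=O)c1c(O)c(Oc2cc(OC)c(Oc3cc(OC)c(OC)c(OC)c3Oc3cc(OC)c(Oc4cc(OC)cc(OC)c4Oc4cc(OC)c(Oc5cc(OC)c(OC)c(OC)c5)c(OC)c4)c(OC)c3)c(OC)c2)c(O)c(C(=O)OCC)c1O
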